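**Plan**
1. The target is read as (2R,3S,4R,5R)-2,5-bis(4-hydroxy-3-methoxyphenyl)-3,4-dimethyloxolan-3-ol (O1, C2 beside the carbinol C3, C4, C5): both aryl and both methyl groups lie on one ring face, the hydroxyl and H-2, H-4, H-5 on the other.
2. Retrosynthetic cuts: first C2–aryl and C2–H (aryllithium, then hydride, on a lactone carbonyl), next C4–H and C5–H (the C4=C5 bond of an enol lactone), then O1–C2 and C3–C4 together, which leaves propiovanillone and a pyruvate.
3. Enabling feature: C3 with its methyl and hydroxyl is a masked pyruvate ketone whose carboxyl carbon is C2, and O1–C5(aryl)=C4(methyl) is the enol of an aryl ethyl ketone, so the ring O1–C2–C3–C4–C5 is that of a 3-hydroxyfuran-2(3H)-one.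
4. Forward order: the only ring is closed in one flask (aldol addition makes C3–C4, enol lactonisation makes O1–C2), then the ring alkene is hydrogenated, the second aryl group is joined at C2, the lactol is reduced and the benzyl ethers are removed.
5. Stereochemistry: C3 comes from a chiral copper Lewis acid, C4 and C5 from hydroxyl-directed hydrogenation, and C2 from hydride attack on the oxocarbenium face that carries only the hydroxyl, so every ring hydrogen is delivered cis to the C3 hydroxyl.

Key step: step 4

Remark: propiovanillone, pyruvic acid, the aryl bromide and all reagents are taken as commercial; both phenols are carried as benzyl ethers.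

**Step 1**
Reactants: 1 1-(4-hydroxy-3-methoxyphenyl)propan-1-one (propiovanillone)
Product: 2 1-[4-(benzyloxy)-3-methoxyphenyl]propan-1-one
Conditions: BnBr, K2CO3, DMF, rt
Reagents that add atoms: benzyl bromide, BrCc1ccccc1
Why: Williamson ether synthesis on the phenoxide, the only site alkylated under carbonate conditions, masks the phenol for the Lewis acid and organolithium steps.

**Step 2**
Reactants: 2 1-[4-(benzyloxy)-3-methoxyphenyl]propan-1-one
Product: 3 {[(1Z)-1-[4-(benzyloxy)-3-methoxyphenyl]prop-1-en-1-yl]oxy}trimethylsilane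
Conditions: LiN(SiMe3)2, THF, −78 °C; Me3SiCl, −78 °C → rt
Reagents that add atoms: chlorotrimethylsilane, C[Si](C)(C)Cl
Why: Kinetic enolisation of an aryl ethyl ketone and O-silylation (silyl enol ether formation) should give mainly the Z enolsilane, whose geometry is of no consequence because C4 returns to sp2 in step 4.

**Step 3**
Reactants: 4 pyruvic acid
Product: 5 pentafluorophenyl 2-oxopropanoate
Conditions: C6F5OH, N,N'-dicyclohexylcarbodiimide, CH2Cl2, 0 °C → rt
Reagents that add atoms: pentafluorophenol, Oc1c(F)c(F)c(F)c(F)c1F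
Why: Carbodiimide-mediated esterification gives an active ester that keeps the 1,2-dicarbonyl needed for two-point binding to copper and carries a leaving group good enough for acyl transfer to an enolate oxygen.

**Step 4**
Reactants: 3 {[(1Z)-1-[4-(benzyloxy)-3-methoxyphenyl]prop-1-en-1-yl]oxy}trimethylsilane; 5 pentafluorophenyl 2-oxopropanoate
Product: 8 (3S)-5-[4-(benzyloxy)-3-methoxyphenyl]-3-hydroxy-3,4-dimethylfuran-2(3H)-one, via silylated aldol adduct 6 (not isolated), via silylated enol lactone 7 (not isolated)
Conditions: Cu(OTf)2 (10 mol%), (S,S)-tBu-box [2,2'-(propane-2,2-diyl)bis((4S)-4-tert-butyl-4,5-dihydrooxazole)] (11 mol%), THF, −78 °C; then DBU, −78 → 0 °C; then 1 M HCl, THF, 0 °C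
Reagents that add atoms: none
Why: The divalent copper centre of the Cu(OTf)2–(S,S)-tBu-box complex binds the ketone and ester carbonyls of 5 in a square-planar chelate, enolsilane 3 adds through an open transition state to the ketone carbon (C3–C4) and silyl transfer releases 6, after which DBU enolises the aryl ketone toward C4 and the enolate oxygen attacks the pentafluorophenyl ester (O1–C2), expelling pentafluorophenoxide to give 7, which loses its silyl group on acidic work-up. The closest known reaction types are the copper–bis(oxazoline)-catalysed Mukaiyama aldol addition of enolsilanes to pyruvate esters and the enol lactonisation of γ-keto acid derivatives, and the overall union of an enol with an α-keto ester parallels the Friedel–Crafts alkylation–lactonisation of phenols with pyruvates to 3-hydroxybenzofuran-2(3H)-ones. The furanone ring closes by 5-exo-trig attack of the enolate oxygen on the ester carbonyl. The only stereocentre, C3, is set by the ligand, whose tert-butyl groups shield the Re face of the bound ketone so that addition to the Si face should give the 3S carbinol, and since C4 returns to sp2 neither the enolsilane geometry nor the syn/anti ratio of 6 matters. The step needs attack at the ketone and not the ester carbonyl (the chelated ketone is the more electrophilic carbon), O- and not C-acylation (C-acylation would close a three-membered ring) and no retro-aldol or dehydration (the tertiary oxygen stays silylated during the base stage, enolisation is possible only toward C4, and 8 cannot aromatise because C3 is quaternary).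

**Step 5**
Reactants: 8 (3S)-5-[4-(benzyloxy)-3-methoxyphenyl]-3-hydroxy-3,4-dimethylfuran-2(3H)-one
Product: 9 (3S,4R,5R)-5-[4-(benzyloxy)-3-methoxyphenyl]-3-hydroxy-3,4-dimethyloxolan-2-one
Conditions: H2 (1–4 bar), [Ir(cod)(PCy3)(py)]PF6 (5 mol%), CH2Cl2, rt
Reagents that add atoms: none
Why: In this hydroxyl-directed homogeneous hydrogenation the cationic iridium centre binds the tertiary allylic hydroxyl and adds both hydrogens to the alkene face syn to it, which is also the face free of the C3 methyl, so that C4 and C5 are set with methyl and aryl cis to the C3 methyl while the benzyl ether is left intact.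

**Step 6**
Reactants: 9 (3S,4R,5R)-5-[4-(benzyloxy)-3-methoxyphenyl]-3-hydroxy-3,4-dimethyloxolan-2-one; 10 1-(benzyloxy)-4-bromo-2-methoxybenzene
Product: 12 (3S,4R,5R)-2,5-bis[4-(benzyloxy)-3-methoxyphenyl]-3,4-dimethyloxolane-2,3-diol (both C2 anomers), via aryllithium 11 (not isolated)
Conditions: 10 (2.3 equiv), n-BuLi, THF, −78 °C; then 9, −78 → −40 °C; aq. NH4Cl
Reagents that add atoms: none
Why: Bromine–lithium exchange followed by aryllithium addition to the lactone carbonyl should stop at the lactolate at low temperature, the first equivalent being spent on the tertiary hydroxyl, the carbonyl having no α-hydrogen to lose, and the new anomeric centre being flattened again in step 7.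

**Step 7**
Reactants: 12 (3S,4R,5R)-2,5-bis[4-(benzyloxy)-3-methoxyphenyl]-3,4-dimethyloxolane-2,3-diol
Product: 13 (2R,3S,4R,5R)-2,5-bis[4-(benzyloxy)-3-methoxyphenyl]-3,4-dimethyloxolan-3-ol
Conditions: Et3SiH, BF3·OEt2, CH2Cl2, −78 → −30 °C
Reagents that add atoms: none
Why: In this ionic hydrogenation of a lactol, BF3·OEt2 ionises the hemiketal to a 2-aryl oxocarbenium ion that cannot lose a proton because C3 is quaternary, and hydride enters from the face that carries only the C3 hydroxyl, opposite the C3 methyl, C4 methyl and C5 aryl, so that C2 is formed with its aryl group cis to the other three carbon substituents.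

**Step 8**
Reactants: 13 (2R,3S,4R,5R)-2,5-bis[4-(benzyloxy)-3-methoxyphenyl]-3,4-dimethyloxolan-3-ol
Product: 14 (2R,3S,4R,5R)-2,5-bis(4-hydroxy-3-methoxyphenyl)-3,4-dimethyloxolan-3-ol
Conditions: H2 (1 atm), 10% Pd/C, EtOAc, rt
Reagents that add atoms: none
Why: Hydrogenolysis of the two benzyl aryl ethers under neutral conditions frees both phenols without touching the stereocentres, the benzylic ring C–O bonds being much slower to cleave than the O-benzyl groups.

**Compound list**
1 | 1-(4-hydroxy-3-methoxyphenyl)propan-1-one (propiovanillone) | CCC(=O)c1ccc(O)c(OC)c1 | starting material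
2 | 1-[4-(benzyloxy)-3-methoxyphenyl]propan-1-one | CCC(=O)c1ccc(OCc2ccccc2)c(OC)c1 | intermediate
3 | {[(1Z)-1-[4-(benzyloxy)-3-methoxyphenyl]prop-1-en-1-yl]oxy}trimethylsilane | C/C=C(\O[Si](C)(C)C)c1ccc(OCc2ccccc2)c(OC)c1 | intermediate
4 | pyruvic acid (2-oxopropanoic acid) | CC(=O)C(O)=O | starting material
5 | pentafluorophenyl 2-oxopropanoate | CC(=O)C(=O)Oc1c(F)c(F)c(F)c(F)c1F | intermediate
6 | pentafluorophenyl (2S)-4-[4-(benzyloxy)-3-methoxyphenyl]-2,3-dimethyl-4-oxo-2-[(trimethylsilyl)oxy]butanoate (both C3 epimers) | COc1cc(C(=O)C(C)[C@](C(=O)Oc2c(F)c(F)c(F)c(F)c2F)(C)O[Si](C)(C)C)ccc1OCc1ccccc1 | intermediate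
7 | (3S)-5-[4-(benzyloxy)-3-methoxyphenyl]-3,4-dimethyl-3-[(trimethylsilyl)oxy]furan-2(3H)-one | O=C1OC(c2ccc(OCc3ccccc3)c(OC)c2)=C(C)[C@]1(C)O[Si](C)(C)C | intermediate
8 | (3S)-5-[4-(benzyloxy)-3-methoxyphenyl]-3-hydroxy-3,4-dimethylfuran-2(3H)-one | O=C1OC(c2ccc(OCc3ccccc3)c(OC)c2)=C(C)[C@]1(C)O | intermediate
9 | (3S,4R,5R)-5-[4-(benzyloxy)-3-methoxyphenyl]-3-hydroxy-3,4-dimethyloxolan-2-one | O=C1O[C@@H](c2ccc(OCc3ccccc3)c(OC)c2)[C@@H](C)[C@]1(C)O | intermediate
10 | 1-(benzyloxy)-4-bromo-2-methoxybenzene | COc1cc(Br)ccc1OCc1ccccc1 | starting material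
11 | [4-(benzyloxy)-3-methoxyphenyl]lithium | [Li]c1ccc(OCc2ccccc2)c(OC)c1 | intermediate
12 | (3S,4R,5R)-2,5-bis[4-(benzyloxy)-3-methoxyphenyl]-3,4-dimethyloxolane-2,3-diol (both C2 anomers) | COc1cc(C2(O)O[C@@H](c3ccc(OCc4ccccc4)c(OC)c3)[C@@H](C)[C@]2(C)O)ccc1OCc1ccccc1 | intermediate
13 | (2R,3S,4R,5R)-2,5-bis[4-(benzyloxy)-3-methoxyphenyl]-3,4-dimethyloxolan-3-ol | COc1cc([C@H]2O[C@@H](c3ccc(OCc4ccccc4)c(OC)c3)[C@@H](C)[C@]2(C)O)ccc1OCc1ccccc1 | intermediate
14 | (2R,3S,4R,5R)-2,5-bis(4-hydroxy-3-methoxyphenyl)-3,4-dimethyloxolan-3-ol (CNP0234919.1) | COc1cc([C@H]2O[C@@H](c3ccc(O)c(OC)c3)[C@@H](C)[C@]2(C)O)ccc1O | target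

**Summary**
Total step count: 8. Longest linear sequence: 7 steps (steps 1, 2, 4, 5, 6, 7, 8, from 1 to 14); step 3 is a one-step branch.

**Steps most likely to fail**

Step 4. During the base stage, β-elimination of the silyloxy group from the ketone enolate may outrun O-acylation, or the active ester may hydrolyse before the ring closes. The fallback sets out from 3 and comes back at 8. The same copper-catalysed Mukaiyama aldol addition is run with commercial methyl pyruvate (CC(=O)C(=O)OC) and worked up with dilute HCl to give methyl (2S)-4-[4-(benzyloxy)-3-methoxyphenyl]-2-hydroxy-2,3-dimethyl-4-oxobutanoate F1. Saponification (LiOH, THF/H2O, 0 °C) gives (2S)-4-[4-(benzyloxy)-3-methoxyphenyl]-2-hydroxy-2,3-dimethyl-4-oxobutanoic acid F2. Dehydrative enol lactonisation of this γ-keto acid with 1-ethyl-3-(3-dimethylaminopropyl)carbodiimide hydrochloride in CH2Cl2 closes it to 8.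

Step 5. The catalyst may fail to turn over at the tetrasubstituted, aryl-conjugated enol ester alkene, or facial control may be lost. The fallback sets out from 8 and comes back at 9 and makes no new compound (F0). It is an ionic hydrogenation (CF3CO2H, Et3SiH, CH2Cl2, −40 → 0 °C): protonation at C4 from the hydroxyl face gives an aryl-stabilised acyloxycarbenium ion at C5, which should take hydride anti to the new C4 methyl.

Step 6. Ring opening of the lactolate may lead to a second addition, or addition at the carbonyl flanked by the quaternary alkoxide carbon may be sluggish. The fallback sets out from 9 and comes back at 12. The lactone is opened with MeNH(OMe)·HCl and AlMe3 (CH2Cl2, 0 °C) to (2S,3R,4R)-4-[4-(benzyloxy)-3-methoxyphenyl]-2,4-dihydroxy-N-methoxy-N,2,3-trimethylbutanamide F3. This is treated at once with excess 11 (Weinreb ketone synthesis); the chelated tetrahedral intermediate cannot add twice, and the hydroxy ketone closes to 12 on work-up.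

**Further compounds**
F1 | step 4 | methyl (2S)-4-[4-(benzyloxy)-3-methoxyphenyl]-2-hydroxy-2,3-dimethyl-4-oxobutanoate (both C3 epimers) | COC(=O)[C@@](C)(O)C(C)C(=O)c1ccc(OCc2ccccc2)c(OC)c1
F2 | step 4 | (2S)-4-[4-(benzyloxy)-3-methoxyphenyl]-2-hydroxy-2,3-dimethyl-4-oxobutanoic acid (both C3 epimers) | OC(=O)[C@@](C)(O)C(C)C(=O)c1ccc(OCc2ccccc2)c(OC)c1
F0 | step 5 | none | none
F3 | step 6 | (2S,3R,4R)-4-[4-(benzyloxy)-3-methoxyphenyl]-2,4-dihydroxy-N-methoxy-N,2,3-trimethylbutanamide | CON(C)C(=O)[C@@](C)(O)[C@H](C)[C@@H](O)c1ccc(OCc2ccccc2)c(OC)c1
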